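**Retrosynthetic overview**

- Locants: ring A is C1(O-acyl)–C2(OH)–C3H2–C4–C9(CH3)–C10(H)CH3 and ring B is C4=C5–C6(=O)–C7(OH)=C8–C9. The last disconnections are the C1–O ester (dienoic acid 32) and the C6/C7 oxygens, which come from a C4=C5 octalin by allylic oxidation and α′-hydroxylation/oxidation.
- The strategy rests on the homoallylic alcohol C2(OH)–C3H2–C4=C5 that links ring A to ring B. It is the retron of a carbonyl-ene reaction: cutting C2–C3 gives aldehyde 17, an α-alkoxy aldehyde tethered through C1–C10 to the quaternary C9 of a 2-methylenecyclohexane (C4=C3H2), with H5 as the transferred hydrogen.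
- Aldehyde 17 comes from acid 8 by one-carbon homologation with 1,3-dithiane through a Weinreb amide; a Felkin–Anh reduction sets C1. Acid 8 comes from propanoate 6 by an enantioselective Ireland–Claisen rearrangement that forms C9–C10 and sets C9, C10 and the exocyclic methylene.
- Ring order: ring B is the carbocycle of the starting keto ester 1 and is present throughout; ring A is closed second, in the ene step. The side-chain acid is made from (S)-2-methylbutan-1-ol.

Key step: step 11

Assumption: the (4R,5R)-diazaborolidine controller is taken to deliver the (2R,1′R)-acid 8; if the first run shows the opposite facial sense, its (4S,5S)-enantiomer is used and nothing else changes; the bromoborane is prepared beforehand from the commercial bis-sulfonamide and BBr3.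

**Route**

Step 1
Reactants: 1 ethyl 2-oxocyclohexane-1-carboxylate
Product: 2 ethyl 2-{[(trifluoromethyl)sulfonyl]oxy}cyclohex-1-ene-1-carboxylate
Conditions: Tf2O, iPr2NEt, CH2Cl2, −78 °C → rt
Reagents that add atoms: trifluoromethanesulfonic anhydride, O=S(=O)(OS(=O)(=O)C(F)(F)F)C(F)(F)F
Why: O-sulfonylation of the enol of the β-keto ester (enol triflate formation) should fix the ring double bond between the ester carbon and the future C9.

Step 2
Reactants: 2 ethyl 2-{[(trifluoromethyl)sulfonyl]oxy}cyclohex-1-ene-1-carboxylate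
Product: 3 ethyl 2-methylcyclohex-1-ene-1-carboxylate
Conditions: MeMgBr, Fe(acac)3 (5 mol %), THF/NMP, −30 °C
Reagents that add atoms: methylmagnesium bromide, C[Mg]Br
Why: Iron-catalysed Kumada-type cross-coupling of the electron-poor alkenyl triflate should outrun attack of the Grignard reagent on the ester at this temperature and keep the double bond in place.

Step 3
Reactants: 3 ethyl 2-methylcyclohex-1-ene-1-carboxylate
Product: 4 (2-methylcyclohex-1-en-1-yl)methanol
Conditions: iBu2AlH (2.5 equiv), CH2Cl2, −78 → 0 °C; aq. KNaC4H4O6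
Reagents that add atoms: none
Why: 1,2-Reduction of the conjugated ester with the aluminium hydride should give the allylic alcohol and leave the tetrasubstituted olefin untouched.

Step 4
Reactants: 4 (2-methylcyclohex-1-en-1-yl)methanol; 5 propanoyl chloride
Product: 6 (2-methylcyclohex-1-en-1-yl)methyl propanoate
Conditions: pyridine, DMAP (cat.), CH2Cl2, 0 °C → rt
Reagents that add atoms: none
Why: DMAP-catalysed O-acylation of a primary allylic alcohol is routine.

Step 5
Reactants: 6 (2-methylcyclohex-1-en-1-yl)methyl propanoate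
Product: 8 (2R)-2-[(1R)-1-methyl-2-methylidenecyclohexyl]propanoic acid, via boron ketene acetal 7 (not isolated)
Conditions: (4R,5R)-2-bromo-1,3-bis{[3,5-bis(trifluoromethyl)phenyl]sulfonyl}-4,5-diphenyl-1,3,2-diazaborolidine (1.2 equiv), iPr2NEt, CH2Cl2, −78 °C; then −20 → 4 °C; aqueous work-up
Reagents that add atoms: none
Why: Soft enolisation with the C2-symmetric bromoborane and iPr2NEt in CH2Cl2 should give ketene acetal 7 with the methyl cis to O–B, and its enantioselective Ireland–Claisen rearrangement through a chair (ring methyl, cis to the CH2O arm, axial; enolate methyl equatorial) forms C9–C10 and sets the quaternary C9, C10 and the exocyclic methylene in one event, the controller choosing the chair enantiomer and the acyloxyborane being hydrolysed in the work-up.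

Step 6
Reactants: 8 (2R)-2-[(1R)-1-methyl-2-methylidenecyclohexyl]propanoic acid
Product: 10 (2R)-N-methoxy-N-methyl-2-[(1R)-1-methyl-2-methylidenecyclohexyl]propanamide, via acid chloride 9 (not isolated)
Conditions: 1-chloro-N,N,2-trimethylprop-1-en-1-amine, CH2Cl2, 0 °C → rt; then MeNHOMe·HCl, pyridine, 0 °C → rt
Reagents that add atoms: N,O-dimethylhydroxylamine hydrochloride, CNOC.Cl
Why: Neutral acid chloride formation with the α-chloroenamine releases no HCl that could add to the 1,1-disubstituted olefin, and amidation with pyridine as base (Weinreb amide formation) should not epimerise C10 through a ketene.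

Step 7
Reactants: 10 (2R)-N-methoxy-N-methyl-2-[(1R)-1-methyl-2-methylidenecyclohexyl]propanamide; 11 1,3-dithiane
Product: 13 (2R)-1-(1,3-dithian-2-yl)-2-[(1R)-1-methyl-2-methylidenecyclohexyl]propan-1-one, via 2-lithio-1,3-dithiane 12 (not isolated)
Conditions: 11, n-BuLi, THF, −30 °C; then 10, −78 → 0 °C; H2O
Reagents that add atoms: none
Why: Corey–Seebach acyl-anion addition to the Weinreb amide should stop at the chelated tetrahedral adduct until work-up, so there is no second addition and no enolisation at C10; the dithiane carbon becomes C2.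

Step 8
Reactants: 13 (2R)-1-(1,3-dithian-2-yl)-2-[(1R)-1-methyl-2-methylidenecyclohexyl]propan-1-one
Product: 14 (1R,2R)-1-(1,3-dithian-2-yl)-2-[(1R)-1-methyl-2-methylidenecyclohexyl]propan-1-ol
Conditions: iBu2AlH, toluene, −78 °C; aq. KNaC4H4O6
Reagents that add atoms: none
Why: Felkin–Anh-controlled hydride reduction: the quaternary C9 stands anti to the incoming hydride, which passes the C10–H, so the C1 oxygen should end anti to the C10 methyl in the C2–C1–C10–C9 zigzag, which is the arrangement that becomes C1–O cis to the C10 methyl in ring A.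

Step 9
Reactants: 14 (1R,2R)-1-(1,3-dithian-2-yl)-2-[(1R)-1-methyl-2-methylidenecyclohexyl]propan-1-ol
Product: 16 2-{(1R,2R)-1-[(4-methoxyphenyl)methoxy]-2-[(1R)-1-methyl-2-methylidenecyclohexyl]propyl}-1,3-dithiane, via sodium alkoxide 15 (not isolated)
Conditions: NaH, DMF, 0 °C; then 4-MeOC6H4CH2Cl, Bu4NI (cat.), 0 °C → rt
Reagents that add atoms: 4-methoxybenzyl chloride, COc1ccc(CCl)cc1
Why: Williamson etherification of the hindered alkoxide with the reactive benzylic halide (iodide catalysis) should install the PMB ether without touching the dithiane C–H.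

Step 10
Reactants: 16 2-{(1R,2R)-1-[(4-methoxyphenyl)methoxy]-2-[(1R)-1-methyl-2-methylidenecyclohexyl]propyl}-1,3-dithiane
Product: 17 (2R,3R)-2-[(4-methoxyphenyl)methoxy]-3-[(1R)-1-methyl-2-methylidenecyclohexyl]butanal
Conditions: MeI, CaCO3, MeCN/H2O (9:1), rt → 40 °C
Reagents that add atoms: water, O
Why: S-Alkylative hydrolysis of the dithiane under carbonate buffering should free the aldehyde without harming the PMB ether, the exocyclic olefin or the epimerisable C1.

Step 11
Reactants: 17 (2R,3R)-2-[(4-methoxyphenyl)methoxy]-3-[(1R)-1-methyl-2-methylidenecyclohexyl]butanal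
Product: 18 (2R,3R,4R,4aR)-3-[(4-methoxyphenyl)methoxy]-4,4a-dimethyl-1,2,3,4,4a,5,6,7-octahydronaphthalen-2-ol
Conditions: Me2AlCl (1.5 equiv), CH2Cl2, −78 → −40 °C; H2O
Reagents that add atoms: none
Why: Me2AlCl binds the aldehyde oxygen through one site, and the activated C2=O adds to C3 of the 1,1-disubstituted olefin while the axial allylic hydrogen on C5 passes to oxygen in a six-centre array, so that C2–C3 forms, the olefin moves to C4=C5, and loss of methane from the aluminium alkoxide makes the step irreversible. The closest known reaction type is the alkylaluminium-halide-promoted type 2 intramolecular carbonyl-ene cyclisation, in which the aldehyde is tethered to the central carbon of the ene unit of a methylenecycloalkane and a bicyclic homoallylic alcohol results. Ring A closes as a six-membered ring through a chair, in the mode that is endo for the olefin (C3 and C4 both inside the new ring) and exo for the carbonyl. The new stereocentre C2 is fixed by that chair: ring B spans C5 and C8, so C8 must lie equatorial on ring A and the C9 methyl axial, which puts the C10 methyl equatorial and the C1 ether axial, and the carbonyl oxygen must be axial on the opposite face to reach H5, so C1–O and C2–OH should come out trans-diaxial as in the target, with the two C–O dipoles opposed because the Lewis acid is not chelated. The step needs face selectivity at the aldehyde and a concerted course instead of a Prins cation; the first is secured by C9, C10 and C1 of the substrate, the second by the proton-scavenging methyl groups on aluminium and by the fact that only C5 carries allylic hydrogens, C9 being quaternary.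

Step 12
Reactants: 18 (2R,3R,4R,4aR)-3-[(4-methoxyphenyl)methoxy]-4,4a-dimethyl-1,2,3,4,4a,5,6,7-octahydronaphthalen-2-ol
Product: 19 tert-butyl{[(2R,3R,4R,4aR)-3-[(4-methoxyphenyl)methoxy]-4,4a-dimethyl-1,2,3,4,4a,5,6,7-octahydronaphthalen-2-yl]oxy}dimethylsilane
Conditions: TBSOTf, 2,6-lutidine, CH2Cl2, −78 → 0 °C
Reagents that add atoms: tert-butyldimethylsilyl trifluoromethanesulfonate, CC(C)(C)[Si](C)(C)OS(=O)(=O)C(F)(F)F
Why: Silylation with the silyl triflate should protect the hindered axial C2 hydroxyl before the oxidations of ring B.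

Step 13
Reactants: 19 tert-butyl{[(2R,3R,4R,4aR)-3-[(4-methoxyphenyl)methoxy]-4,4a-dimethyl-1,2,3,4,4a,5,6,7-octahydronaphthalen-2-yl]oxy}dimethylsilane
Product: 20 (4aR,5R,6R,7R)-7-{[tert-butyl(dimethyl)silyl]oxy}-6-[(4-methoxyphenyl)methoxy]-4a,5-dimethyl-4,4a,5,6,7,8-hexahydronaphthalen-2(3H)-one
Conditions: CrO3, 3,5-dimethylpyrazole, CH2Cl2, −20 °C
Reagents that add atoms: chromium trioxide, O=[Cr](=O)=O
Why: Allylic oxidation with the CrO3–3,5-dimethylpyrazole complex should take the CH2 next to the CH end of the trisubstituted olefin (C6), as in the oxidation of valencene-type octalins to nootkatone-type enones, while C3 is flanked by the fully substituted C4 and deactivated by the neighbouring C2 silyl ether.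

Step 14
Reactants: 20 (4aR,5R,6R,7R)-7-{[tert-butyl(dimethyl)silyl]oxy}-6-[(4-methoxyphenyl)methoxy]-4a,5-dimethyl-4,4a,5,6,7,8-hexahydronaphthalen-2(3H)-one
Product: 22 (4aR,5R,6R,7R)-7-{[tert-butyl(dimethyl)silyl]oxy}-3-hydroxy-6-[(4-methoxyphenyl)methoxy]-4a,5-dimethyl-4,4a,5,6,7,8-hexahydronaphthalen-2(3H)-one (C7 hydroxyl; both C7 epimers are used), via sodium dienolate 21 (not isolated)
Conditions: NaN(SiMe3)2, THF, −78 °C; then (±)-trans-3-phenyl-2-(phenylsulfonyl)oxaziridine, −78 °C; H2O
Reagents that add atoms: trans-3-phenyl-2-(phenylsulfonyl)oxaziridine, O=S(=O)(N1OC1c1ccccc1)c1ccccc1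
Why: Kinetic α′-deprotonation at C7 gives the cross-conjugated dienolate, and electrophilic hydroxylation with the N-sulfonyloxaziridine (Davis oxidation) should put oxygen on C7, whose configuration is lost in the next step.

Step 15
Reactants: 22 (4aR,5R,6R,7R)-7-{[tert-butyl(dimethyl)silyl]oxy}-3-hydroxy-6-[(4-methoxyphenyl)methoxy]-4a,5-dimethyl-4,4a,5,6,7,8-hexahydronaphthalen-2(3H)-one
Product: 24 (4aS,5R,6R,7R)-7-{[tert-butyl(dimethyl)silyl]oxy}-3-hydroxy-6-[(4-methoxyphenyl)methoxy]-4a,5-dimethyl-5,6,7,8-tetrahydronaphthalen-2(4aH)-one, via 6,7-dione 23 (not isolated)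
Conditions: Dess–Martin periodinane, CH2Cl2, rt
Reagents that add atoms: none
Why: Dess–Martin oxidation of the α-ketol gives the ene-1,2-dione, which should enolise toward C8 (the only α-hydrogens) to the cross-conjugated diosphenol.

Step 16
Reactants: 24 (4aS,5R,6R,7R)-7-{[tert-butyl(dimethyl)silyl]oxy}-3-hydroxy-6-[(4-methoxyphenyl)methoxy]-4a,5-dimethyl-5,6,7,8-tetrahydronaphthalen-2(4aH)-one
Product: 25 (4aS,5R,6R,7R)-3,7-bis{[tert-butyl(dimethyl)silyl]oxy}-6-[(4-methoxyphenyl)methoxy]-4a,5-dimethyl-5,6,7,8-tetrahydronaphthalen-2(4aH)-one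
Conditions: TBSCl, imidazole, DMF, rt
Reagents that add atoms: tert-butyldimethylsilyl chloride, CC(C)(C)[Si](C)(C)Cl
Why: O-Silylation of the acidic enol hydroxyl masks the diosphenol so that only the C1 hydroxyl can be acylated later.

Step 17
Reactants: 25 (4aS,5R,6R,7R)-3,7-bis{[tert-butyl(dimethyl)silyl]oxy}-6-[(4-methoxyphenyl)methoxy]-4a,5-dimethyl-5,6,7,8-tetrahydronaphthalen-2(4aH)-one
Product: 26 (4aS,5R,6R,7R)-3,7-bis{[tert-butyl(dimethyl)silyl]oxy}-6-hydroxy-4a,5-dimethyl-5,6,7,8-tetrahydronaphthalen-2(4aH)-one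
Conditions: DDQ, CH2Cl2/pH 7 phosphate buffer, 0 °C
Reagents that add atoms: none
Why: Oxidative cleavage of the PMB ether (benzylic hydride abstraction by DDQ, then hydrolysis of the hemiacetal) should free the C1 hydroxyl, the electron-poor 2-silyloxydienone and the alkyl silyl ether being inert to the quinone.

Step 18
Reactants: 27 (2S)-2-methylbutan-1-ol
Product: 28 (2S)-2-methylbutanal
Conditions: TEMPO (cat.), KBr (cat.), NaOCl, NaHCO3 buffer, CH2Cl2/H2O, 0 °C
Reagents that add atoms: none
Why: Nitroxyl-catalysed hypochlorite oxidation (Anelli oxidation) in a buffered two-phase system should stop at the aldehyde without racemising the α-stereocentre, which is the future C6′.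

Step 19
Reactants: 28 (2S)-2-methylbutanal; 29 ethyl (2E)-4-(diethoxyphosphoryl)but-2-enoate
Product: 31 ethyl (2E,4E,6S)-6-methylocta-2,4-dienoate, via lithiated phosphonate 30 (not isolated)
Conditions: 29, LiN(SiMe3)2, THF, −78 °C; then 28, −78 → 0 °C
Reagents that add atoms: none
Why: Vinylogous Horner–Wadsworth–Emmons olefination with the preformed stabilised anion should give the (2E,4E)-dienoate, and the low temperature keeps the aldehyde from enolising.

Step 20
Reactants: 31 ethyl (2E,4E,6S)-6-methylocta-2,4-dienoate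
Product: 32 (2E,4E,6S)-6-methylocta-2,4-dienoic acid
Conditions: LiOH, THF/H2O, rt; then 1 M HCl
Reagents that add atoms: lithium hydroxide, [Li+].[OH-]
Why: Saponification of the ethyl ester leaves the diene geometry and the remote stereocentre alone.

Step 21
Reactants: 26 (4aS,5R,6R,7R)-3,7-bis{[tert-butyl(dimethyl)silyl]oxy}-6-hydroxy-4a,5-dimethyl-5,6,7,8-tetrahydronaphthalen-2(4aH)-one; 32 (2E,4E,6S)-6-methylocta-2,4-dienoic acid
Product: 34 (4aS,5R,6R,7R)-3,7-bis{[tert-butyl(dimethyl)silyl]oxy}-4a,5-dimethyl-2-oxo-2,4a,5,6,7,8-hexahydronaphthalen-6-yl (2E,4E,6S)-6-methylocta-2,4-dienoate, via mixed anhydride 33 (not isolated)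
Conditions: 32, 2,4,6-Cl3C6H2COCl, Et3N, toluene, rt; then 26, DMAP, toluene, rt → 40 °C
Reagents that add atoms: none
Why: Yamaguchi esterification, in which DMAP attacks the unhindered dienoyl carbonyl of the mixed anhydride, is the standard way to acylate a hindered secondary alcohol with a conjugated acid, and the C1 hydroxyl is the only free one.

Step 22
Reactants: 34 (4aS,5R,6R,7R)-3,7-bis{[tert-butyl(dimethyl)silyl]oxy}-4a,5-dimethyl-2-oxo-2,4a,5,6,7,8-hexahydronaphthalen-6-yl (2E,4E,6S)-6-methylocta-2,4-dienoate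
Product: 35 Septeremophilane G
Conditions: HF·pyridine, pyridine, THF, 0 °C → rt
Reagents that add atoms: none
Why: Fluoride cleavage of both Si–O bonds under buffered acidic conditions should free the C2 hydroxyl and the diosphenol without the C1 → C2 acyl shift that a basic fluoride source could cause.

**Compound list**

1 | ethyl 2-oxocyclohexane-1-carboxylate | CCOC(=O)C1CCCCC1=O | starting material
2 | ethyl 2-{[(trifluoromethyl)sulfonyl]oxy}cyclohex-1-ene-1-carboxylate | CCOC(=O)C1=C(OS(=O)(=O)C(F)(F)F)CCCC1 | intermediate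
3 | ethyl 2-methylcyclohex-1-ene-1-carboxylate | CCOC(=O)C1=C(C)CCCC1 | intermediate
4 | (2-methylcyclohex-1-en-1-yl)methanol | OCC1=C(C)CCCC1 | intermediate
5 | propanoyl chloride | CCC(=O)Cl | starting material
6 | (2-methylcyclohex-1-en-1-yl)methyl propanoate | CCC(=O)OCC1=C(C)CCCC1 | intermediate
7 | boron ketene acetal, (4R,5R)-1,3-bis{[3,5-bis(trifluoromethyl)phenyl]sulfonyl}-2-({(1E)-1-[(2-methylcyclohex-1-en-1-yl)methoxy]prop-1-en-1-yl}oxy)-4,5-diphenyl-1,3,2-diazaborolidine (methyl cis to O–B) | C/C=C(/OCC1=C(C)CCCC1)OB1N(S(=O)(=O)c2cc(C(F)(F)F)cc(C(F)(F)F)c2)[C@H](c2ccccc2)[C@@H](c2ccccc2)N1S(=O)(=O)c1cc(C(F)(F)F)cc(C(F)(F)F)c1 | intermediate (not isolated)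
8 | (2R)-2-[(1R)-1-methyl-2-methylidenecyclohexyl]propanoic acid | OC(=O)[C@H](C)[C@@]1(C)CCCCC1=C | intermediate
9 | (2R)-2-[(1R)-1-methyl-2-methylidenecyclohexyl]propanoyl chloride | ClC(=O)[C@H](C)[C@@]1(C)CCCCC1=C | intermediate (not isolated)
10 | (2R)-N-methoxy-N-methyl-2-[(1R)-1-methyl-2-methylidenecyclohexyl]propanamide | CON(C)C(=O)[C@H](C)[C@@]1(C)CCCCC1=C | intermediate
11 | 1,3-dithiane | C1CSCSC1 | starting material
12 | 2-lithio-1,3-dithiane | [Li]C1SCCCS1 | intermediate (not isolated)
13 | (2R)-1-(1,3-dithian-2-yl)-2-[(1R)-1-methyl-2-methylidenecyclohexyl]propan-1-one | O=C(C1SCCCS1)[C@H](C)[C@@]1(C)CCCCC1=C | intermediate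
14 | (1R,2R)-1-(1,3-dithian-2-yl)-2-[(1R)-1-methyl-2-methylidenecyclohexyl]propan-1-ol | S1CCCSC1[C@H](O)[C@H](C)[C@@]1(C)CCCCC1=C | intermediate
15 | sodium alkoxide of 14 | S1CCCSC1[C@H]([O-])[C@H](C)[C@@]1(C)CCCCC1=C.[Na+] | intermediate (not isolated)
16 | 2-{(1R,2R)-1-[(4-methoxyphenyl)methoxy]-2-[(1R)-1-methyl-2-methylidenecyclohexyl]propyl}-1,3-dithiane | S1CCCSC1[C@H](OCc1ccc(OC)cc1)[C@H](C)[C@@]1(C)CCCCC1=C | intermediate
17 | (2R,3R)-2-[(4-methoxyphenyl)methoxy]-3-[(1R)-1-methyl-2-methylidenecyclohexyl]butanal | O=C[C@H](OCc1ccc(OC)cc1)[C@H](C)[C@@]1(C)CCCCC1=C | intermediate (key-step precursor)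
18 | (2R,3R,4R,4aR)-3-[(4-methoxyphenyl)methoxy]-4,4a-dimethyl-1,2,3,4,4a,5,6,7-octahydronaphthalen-2-ol | COc1ccc(CO[C@H]2[C@H](O)CC3=CCCC[C@]3(C)[C@H]2C)cc1 | intermediate (key-step product)
19 | tert-butyl{[(2R,3R,4R,4aR)-3-[(4-methoxyphenyl)methoxy]-4,4a-dimethyl-1,2,3,4,4a,5,6,7-octahydronaphthalen-2-yl]oxy}dimethylsilane | COc1ccc(CO[C@H]2[C@H](O[Si](C)(C)C(C)(C)C)CC3=CCCC[C@]3(C)[C@H]2C)cc1 | intermediate
20 | (4aR,5R,6R,7R)-7-{[tert-butyl(dimethyl)silyl]oxy}-6-[(4-methoxyphenyl)methoxy]-4a,5-dimethyl-4,4a,5,6,7,8-hexahydronaphthalen-2(3H)-one | COc1ccc(CO[C@H]2[C@H](O[Si](C)(C)C(C)(C)C)CC3=CC(=O)CC[C@]3(C)[C@H]2C)cc1 | intermediate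
21 | sodium cross-conjugated dienolate of 20 (C6–O−, C6=C7) | COc1ccc(CO[C@H]2[C@H](O[Si](C)(C)C(C)(C)C)CC3=CC([O-])=CC[C@]3(C)[C@H]2C)cc1.[Na+] | intermediate (not isolated)
22 | (4aR,5R,6R,7R)-7-{[tert-butyl(dimethyl)silyl]oxy}-3-hydroxy-6-[(4-methoxyphenyl)methoxy]-4a,5-dimethyl-4,4a,5,6,7,8-hexahydronaphthalen-2(3H)-one (C7 hydroxyl, both epimers) | COc1ccc(CO[C@H]2[C@H](O[Si](C)(C)C(C)(C)C)CC3=CC(=O)C(O)C[C@]3(C)[C@H]2C)cc1 | intermediate
23 | (4aR,5R,6R,7R)-7-{[tert-butyl(dimethyl)silyl]oxy}-6-[(4-methoxyphenyl)methoxy]-4a,5-dimethyl-4,4a,5,6,7,8-hexahydronaphthalene-2,3-dione (the 6,7-dione) | COc1ccc(CO[C@H]2[C@H](O[Si](C)(C)C(C)(C)C)CC3=CC(=O)C(=O)C[C@]3(C)[C@H]2C)cc1 | intermediate (not isolated)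
24 | (4aS,5R,6R,7R)-7-{[tert-butyl(dimethyl)silyl]oxy}-3-hydroxy-6-[(4-methoxyphenyl)methoxy]-4a,5-dimethyl-5,6,7,8-tetrahydronaphthalen-2(4aH)-one | COc1ccc(CO[C@H]2[C@H](O[Si](C)(C)C(C)(C)C)CC3=CC(=O)C(O)=C[C@]3(C)[C@H]2C)cc1 | intermediate
25 | (4aS,5R,6R,7R)-3,7-bis{[tert-butyl(dimethyl)silyl]oxy}-6-[(4-methoxyphenyl)methoxy]-4a,5-dimethyl-5,6,7,8-tetrahydronaphthalen-2(4aH)-one | COc1ccc(CO[C@H]2[C@H](O[Si](C)(C)C(C)(C)C)CC3=CC(=O)C(O[Si](C)(C)C(C)(C)C)=C[C@]3(C)[C@H]2C)cc1 | intermediate
26 | (4aS,5R,6R,7R)-3,7-bis{[tert-butyl(dimethyl)silyl]oxy}-6-hydroxy-4a,5-dimethyl-5,6,7,8-tetrahydronaphthalen-2(4aH)-one | O[C@H]1[C@H](O[Si](C)(C)C(C)(C)C)CC2=CC(=O)C(O[Si](C)(C)C(C)(C)C)=C[C@]2(C)[C@H]1C | intermediate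
27 | (2S)-2-methylbutan-1-ol | CC[C@H](C)CO | starting material
28 | (2S)-2-methylbutanal | CC[C@H](C)C=O | intermediate
29 | ethyl (2E)-4-(diethoxyphosphoryl)but-2-enoate | CCOC(=O)/C=C/CP(=O)(OCC)OCC | starting material
30 | lithium salt of 29 (carbanion α to phosphorus) | CCOC(=O)/C=C/[CH-]P(=O)(OCC)OCC.[Li+] | intermediate (not isolated)
31 | ethyl (2E,4E,6S)-6-methylocta-2,4-dienoate | CC[C@H](C)/C=C/C=C/C(=O)OCC | intermediate
32 | (2E,4E,6S)-6-methylocta-2,4-dienoic acid | CC[C@H](C)/C=C/C=C/C(=O)O | intermediate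
33 | (2E,4E,6S)-6-methylocta-2,4-dienoic 2,4,6-trichlorobenzoic anhydride | CC[C@H](C)/C=C/C=C/C(=O)OC(=O)c1c(Cl)cc(Cl)cc1Cl | intermediate (not isolated)
34 | (4aS,5R,6R,7R)-3,7-bis{[tert-butyl(dimethyl)silyl]oxy}-4a,5-dimethyl-2-oxo-2,4a,5,6,7,8-hexahydronaphthalen-6-yl (2E,4E,6S)-6-methylocta-2,4-dienoate | CC[C@H](C)/C=C/C=C/C(=O)O[C@H]1[C@H](O[Si](C)(C)C(C)(C)C)CC2=CC(=O)C(O[Si](C)(C)C(C)(C)C)=C[C@]2(C)[C@H]1C | intermediate
35 | Septeremophilane G, (4aS,5R,6R,7R)-3,7-dihydroxy-4a,5-dimethyl-2-oxo-2,4a,5,6,7,8-hexahydronaphthalen-6-yl (2E,4E,6S)-6-methylocta-2,4-dienoate | CC[C@H](C)/C=C/C=C/C(=O)O[C@H]1[C@H](O)CC2=CC(=O)C(O)=C[C@]2(C)[C@H]1C | target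

**Step count and risks**

Total step count: 22. Longest linear sequence: 19 steps (steps 1–17, 21 and 22); the side-chain acid takes steps 18–20.

The three steps most likely to fail:

1. Step 11 (carbonyl-ene closure). Face selectivity at the aldehyde may be lost if the closure runs through a boat, through a two-point-bound aluminium complex of C1–O and C2=O, or stepwise as a Prins reaction with the oxygen equatorial; the C2 epimer would then form. The fallback corrects C2 after the ring is closed instead of controlling it in the closure. Setting out from 17, the cyclisation then gives the C2-epimeric alcohol, (2S,3R,4R,4aR)-3-[(4-methoxyphenyl)methoxy]-4,4a-dimethyl-1,2,3,4,4a,5,6,7-octahydronaphthalen-2-ol F1. Its equatorial hydroxyl is inverted by a Mitsunobu reaction (4-nitrobenzoic acid, PPh3, diisopropyl azodicarboxylate, toluene, 0 °C → rt) to the axial ester, (2R,3R,4R,4aR)-3-[(4-methoxyphenyl)methoxy]-4,4a-dimethyl-1,2,3,4,4a,5,6,7-octahydronaphthalen-2-yl 4-nitrobenzoate F2. Methanolysis (K2CO3, MeOH, rt) comes back to the route at 18.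

2. Step 5 (enantioselective Ireland–Claisen). The sigmatropic shift onto a tetrasubstituted olefin may be slow, the bias of the controller may be transferred incompletely (erosion of enantiomeric purity), or part of the material may pass through a boat (C10 epimer). The fallback replaces reagent control by a diastereoselective rearrangement and a resolution. Setting out from 6, enolisation with LiN(iPr)2 in THF/DMPU at −78 °C and trapping with Me3SiCl give the silyl ketene acetal with the methyl cis to O–Si, trimethyl({(1Z)-1-[(2-methylcyclohex-1-en-1-yl)methoxy]prop-1-en-1-yl}oxy)silane F3. It rearranges through the same chair on warming to rt and, after hydrolysis, gives the racemic acid of the same relative configuration, rac-(2R*)-2-[(1R*)-1-methyl-2-methylidenecyclohexyl]propanoic acid F4. Crystallisation with 1-phenylethylamine (of whichever handedness precipitates the wanted enantiomer) gives the salt 1-phenylethylammonium (2R)-2-[(1R)-1-methyl-2-methylidenecyclohexyl]propanoate F5, and acidification comes back to the route at 8.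

3. Step 13 (allylic oxidation). Hydrogen abstraction may occur at the benzylic CH2 of the PMB ether (oxidation to the 4-methoxybenzoate or loss of the group) or at C3 instead of C6. The fallback delivers oxygen to C4 and then transposes it to C6. Setting out from 19, a Schenck ene reaction with singlet oxygen (O2, hν, tetraphenylporphyrin, CH2Cl2, 0 °C) should add oxygen at the fully substituted C4 and take hydrogen from C6, giving the tertiary allylic hydroperoxide of 19 with C4–OOH and the olefin at C5=C6, F6. Reduction with PPh3 gives the corresponding tertiary allylic alcohol with C4–OH and C5=C6, F7. Oxidative 1,3-transposition with pyridinium chlorochromate (C5H5NH[CrO3Cl], CH2Cl2, rt; Babler–Dauben oxidation) comes back to the route at 20.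

**Further compounds**

F1 | step 11 | (2S,3R,4R,4aR)-3-[(4-methoxyphenyl)methoxy]-4,4a-dimethyl-1,2,3,4,4a,5,6,7-octahydronaphthalen-2-ol (C2 epimer of 18) | COc1ccc(CO[C@H]2[C@@H](O)CC3=CCCC[C@]3(C)[C@H]2C)cc1
F2 | step 11 | (2R,3R,4R,4aR)-3-[(4-methoxyphenyl)methoxy]-4,4a-dimethyl-1,2,3,4,4a,5,6,7-octahydronaphthalen-2-yl 4-nitrobenzoate | COc1ccc(CO[C@H]2[C@H](OC(=O)c3ccc(cc3)[N+](=O)[O-])CC3=CCCC[C@]3(C)[C@H]2C)cc1
F3 | step 5 | trimethyl({(1Z)-1-[(2-methylcyclohex-1-en-1-yl)methoxy]prop-1-en-1-yl}oxy)silane (methyl cis to O–Si) | C/C=C(/OCC1=C(C)CCCC1)O[Si](C)(C)C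
F4 | step 5 | rac-(2R*)-2-[(1R*)-1-methyl-2-methylidenecyclohexyl]propanoic acid (racemate, both enantiomers written) | OC(=O)[C@H](C)[C@@]1(C)CCCCC1=C.OC(=O)[C@@H](C)[C@]1(C)CCCCC1=C
F5 | step 5 | 1-phenylethylammonium (2R)-2-[(1R)-1-methyl-2-methylidenecyclohexyl]propanoate (the amine, a single enantiomer, is written without its configuration) | CC([NH3+])c1ccccc1.[O-]C(=O)[C@H](C)[C@@]1(C)CCCCC1=C
F6 | step 13 | tertiary allylic hydroperoxide of 19: C4–OOH, olefin at C5=C6, C2–OTBS and C1–OPMB unchanged (C4 configuration open) | COc1ccc(CO[C@H]2[C@H](O[Si](C)(C)C(C)(C)C)CC3(OO)C=CCC[C@]3(C)[C@H]2C)cc1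
F7 | step 13 | tertiary allylic alcohol from F6: C4–OH, olefin at C5=C6 (C4 configuration open) | COc1ccc(CO[C@H]2[C@H](O[Si](C)(C)C(C)(C)C)CC3(O)C=CCC[C@]3(C)[C@H]2C)cc1
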